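Numbering: pyran C1, O2, C3, C4; carbocycle C4a, C5–C8, C8a; primes mark the isochroman half. Retrosynthetic cuts, in order: the C1=C8a quinone methide goes back to the C1H2 level, which makes both halves identical (C2 symmetry). Then C5–CH3/C5′–CH3, then C1–C8a with C1–O2 and their primed twins, and last C4–C4a and C4′–C4a′.
Enabling feature: both halves carry the same chain C4a–C4(CH3)–C3(CH3)–O2 with the 3,4-trans (threo) relation and the same (3R,4S) configuration. This is what an aryl carbanion at C4a produces by anti attack on meso cis-2,3-epoxybutane. Without C1 and the C5 methyl, each carbocycle is also symmetric about its C7–C4a axis, with only H at C5 and C8a.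
Forward order: the C7–CH2–C7′ diarylmethane is built first and brominated at C4a/C4a′. Both side chains are then attached in one operation, both pyran rings close together, the C5 methyls are added, the phenols are freed, and one pyran is dehydrogenated.
Stereochemistry: all four centres arise in the epoxide opening. The relative configuration comes from SN2 inversion and the absolute configuration from a chiral diamine on lithium. It is upgraded statistically because the reaction occurs twice in one molecule, and no later step touches C3 or C4.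

Key step: step 6

Assumption 1: (−)-sparteine is written as ligand on the premise that its aryllithium complex attacks the (S)-configured carbon of the epoxide; should the sense be opposite, commercial (+)-sparteine takes its place with nothing else changed.
Assumption 2: the 6-hydroxy-8-oxo and 8-hydroxy-6-oxo forms of the quinone methide half are rapidly interconverting tautomers; the product is drawn as the 6-hydroxy-8-oxo form of the target structure.

Step 1
Reactants: 1 1,3-dimethoxybenzene; 2 2,6-dimethoxybenzaldehyde
Product: 4 bis(2,6-dimethoxyphenyl)methanol, via 2,6-dimethoxyphenyllithium 3 (not isolated)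
Conditions: n-BuLi, THF, 0 °C to rt; 2, −78 °C to rt; H2O
Reagents that add atoms: none
Why: Directed ortho-metalation takes place between the two methoxy groups, and 1,2-addition of the resulting aryllithium to the aldehyde forms the future C7–CH2–C7′ link at the carbinol level.

Step 2
Reactants: 4 bis(2,6-dimethoxyphenyl)methanol
Product: 5 bis(2,6-dimethoxyphenyl)methane
Conditions: Et3SiH, TFA, CH2Cl2, 0 °C
Reagents that add atoms: none
Why: Ionic hydrogenation: acid ionises the benzhydrol to a cation stabilised by four ortho-methoxy groups, which takes hydride from the silane, while low temperature and short contact time keep acid-induced aryl–CH2 cleavage in check.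

Step 3
Reactants: 5 bis(2,6-dimethoxyphenyl)methane
Product: 7 bis(4-bromo-2,6-dimethoxyphenyl)methane, via bis(pinacol boronate) 6 (not isolated)
Conditions: [Ir(OMe)(cod)]2 (cat.), dtbpy (cat.), B2pin2 (2.2 equiv), THF, 80 °C; evaporate; CuBr2 (6 equiv), MeOH–H2O–THF, 80 °C
Reagents that add atoms: copper(II) bromide, [Cu+2].[Br-].[Br-]; bis(pinacolato)diboron, CC1(C)OB(OC1(C)C)B1OC(C)(C)C(C)(C)O1 (its boryl groups are held only by 6)
Why: Iridium-catalysed C–H borylation is governed by sterics and reaches only the C–H bond without an ortho neighbour, the one para to the bridge on each ring, and copper(II)-mediated bromodeboronation in the same flask puts bromine on a carbon (meta to both ethers) that electrophilic bromination would not choose.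

Step 4
Reactants: 7 bis(4-bromo-2,6-dimethoxyphenyl)methane
Product: 8 2,2'-methylenebis(5-bromobenzene-1,3-diol)
Conditions: BBr3 (6 equiv), CH2Cl2, −78 °C to rt; H2O
Reagents that add atoms: none
Why: Lewis-acid cleavage of aryl methyl ethers with BBr3 is done here, on a compound with no other sensitive group, because the methyl ethers (needed for the metalation and to keep the borylation off the protecting groups) could later be removed only under conditions that endanger the benzylic pyran ethers.

Step 5
Reactants: 8 2,2'-methylenebis(5-bromobenzene-1,3-diol)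
Product: 9 bis[2,6-bis(benzyloxy)-4-bromophenyl]methane
Conditions: BnBr (5 equiv), K2CO3, DMF, 60 °C
Reagents that add atoms: benzyl bromide, BrCc1ccccc1
Why: Williamson ether synthesis installs a group that tolerates aryllithiums, BF3 at low temperature and NBS, and that leaves at the end by neutral hydrogenolysis.

Step 6
Reactants: 9 bis[2,6-bis(benzyloxy)-4-bromophenyl]methane; 10 cis-2,3-epoxybutane (meso, excess)
Product: 12 bis{2,6-bis(benzyloxy)-4-[(2S,3R)-3-hydroxybutan-2-yl]phenyl}methane, via dilithio diarylmethane 11 (not isolated)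
Conditions: t-BuLi (4.1 equiv), Et2O–toluene, −78 °C; (−)-sparteine (2.4 equiv); 10 (5 equiv), then BF3·OEt2 (3 equiv) slowly, −78 °C; H2O
Reagents that add atoms: none
Why: Bromine–lithium exchange gives 11, whose two sparteine-bound C–Li carbons each attack a BF3-activated molecule of 10 from the side opposite to the C–O bond (SN2), forming C4–C4a and C4′–C4a′; no ring is closed. The closest known reaction type is the enantioselective desymmetrisation of meso-epoxides with an organolithium, a chiral diamine and BF3·OEt2, here run twice on one molecule. C4 and C4′ arise by inversion at the attacked carbon and C3 and C3′ keep the configuration of the untouched C–O carbon, so the cis-epoxide can give only the threo relation, while the absolute sense (attack on the (S)-carbon of 10, giving benzylic S and carbinol R) is set by the ligand on lithium. The selectivity needed is the choice between the two enantiotopic epoxide carbons; since the two events are independent, a wrong event ends mostly in the meso diastereomer, which is removed by chromatography or crystallisation, and the remaining C2-symmetric diol is enriched (Horeau-type amplification). The substrate helps because each C–Li carbon is flanked by two C–H bonds, so the hindered internal epoxide can be reached, because the benzyloxy groups sit meta and cannot compete with the ligand for lithium, and because each ring is symmetric about its C7–C4a axis, so no regiochemical question arises here or in the later pyran closure.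

Step 7
Reactants: 12 bis{2,6-bis(benzyloxy)-4-[(2S,3R)-3-hydroxybutan-2-yl]phenyl}methane
Product: 14 7,7'-methylenebis[(3R,4S)-6,8-bis(benzyloxy)-3,4-dimethylisochromane], via bis(methoxymethyl) ether 13 (not isolated)
Conditions: CH2(OMe)2 (10 equiv), TMSOTf (20 mol %), CH2Cl2, 0 °C
Reagents that add atoms: dimethoxymethane, COCOC
Why: Oxa-Pictet–Spengler reaction: acetal exchange gives 13, whose oxocarbenium ion is attacked by the ring carbon next to the side chain (ortho and para to the two benzyloxy groups), the two such carbons of each ring being equivalent so that only one product can form, and the C3–O bond is never broken, so C3 and C4 are kept.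

Step 8
Reactants: 14 7,7'-methylenebis[(3R,4S)-6,8-bis(benzyloxy)-3,4-dimethylisochromane]
Product: 15 7,7'-methylenebis[(3R,4S)-6,8-bis(benzyloxy)-5-bromo-3,4-dimethylisochromane]
Conditions: NBS (2.1 equiv), MeCN–CH2Cl2, 0 °C, dark
Reagents that add atoms: N-bromosuccinimide, O=C1CCC(=O)N1Br
Why: Electrophilic aromatic bromination in a polar solvent goes to C5 and C5′, the only aromatic C–H bonds left on the activated rings (ortho and para to the ether oxygens), while the unactivated benzyl rings stay untouched.

Step 9
Reactants: 15 7,7'-methylenebis[(3R,4S)-6,8-bis(benzyloxy)-5-bromo-3,4-dimethylisochromane]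
Product: 17 7,7'-methylenebis[(3R,4S)-6,8-bis(benzyloxy)-3,4,5-trimethylisochromane], via 5,5'-dilithio bis-isochromane 16 (not isolated)
Conditions: n-BuLi (2.4 equiv), THF, −78 °C; MeI (6 equiv), −78 °C to rt
Reagents that add atoms: iodomethane, CI
Why: Bromine–lithium exchange is faster at −78 °C than deprotonation of any benzylic C–H bond, and the aryllithium, supported by the neighbouring ether oxygen, is alkylated by the small electrophile iodomethane.

Step 10
Reactants: 17 7,7'-methylenebis[(3R,4S)-6,8-bis(benzyloxy)-3,4,5-trimethylisochromane]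
Product: 18 7,7'-methylenebis[(3R,4S)-3,4,5-trimethylisochromane-6,8-diol]
Conditions: H2 (1 atm), 10% Pd/C, EtOAc–MeOH, rt
Reagents that add atoms: none
Why: Catalytic hydrogenolysis cleaves the four aryl benzyl ethers quickly under neutral conditions, whereas the cyclic C1–O2 benzylic ether, flanked on both sides, is far slower, and no stereocentre is affected.

Step 11
Reactants: 18 7,7'-methylenebis[(3R,4S)-3,4,5-trimethylisochromane-6,8-diol]
Product: 19 dicitrinone I
Conditions: DDQ (1.0 equiv), 1,4-dioxane, 0 °C to rt
Reagents that add atoms: none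
Why: Dehydrogenation by hydride abstraction with DDQ: among the benzylic C–H bonds only C1–H has the ring oxygen O2 as well as an ortho (C8) and a para (C6) hydroxyl behind it, so it should react ahead of the bridge CH2 and the C5 methyl, loss of a phenolic proton from the oxocarbenium ion gives the vinylogous-acid quinone methide, the two halves of 18 are homotopic so either one leads to 19, and one equivalent of oxidant limits a second dehydrogenation.

Compound list
1 | 1,3-dimethoxybenzene | COc1cccc(OC)c1 | starting material
2 | 2,6-dimethoxybenzaldehyde | COc1cccc(OC)c1C=O | starting material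
3 | 2,6-dimethoxyphenyllithium | [Li]c1c(OC)cccc1OC | intermediate
4 | bis(2,6-dimethoxyphenyl)methanol | OC(c1c(OC)cccc1OC)c2c(OC)cccc2OC | intermediate
5 | bis(2,6-dimethoxyphenyl)methane | C(c1c(OC)cccc1OC)c2c(OC)cccc2OC | intermediate
6 | bis[2,6-dimethoxy-4-(4,4,5,5-tetramethyl-1,3,2-dioxaborolan-2-yl)phenyl]methane | C(c1c(OC)cc(cc1OC)B2OC(C)(C)C(C)(C)O2)c3c(OC)cc(cc3OC)B4OC(C)(C)C(C)(C)O4 | intermediate
7 | bis(4-bromo-2,6-dimethoxyphenyl)methane | C(c1c(OC)cc(Br)cc1OC)c2c(OC)cc(Br)cc2OC | intermediate
8 | 2,2'-methylenebis(5-bromobenzene-1,3-diol) | C(c1c(O)cc(Br)cc1O)c2c(O)cc(Br)cc2O | intermediate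
9 | bis[2,6-bis(benzyloxy)-4-bromophenyl]methane | C(c1c(OCc2ccccc2)cc(Br)cc1OCc3ccccc3)c4c(OCc5ccccc5)cc(Br)cc4OCc6ccccc6 | intermediate
10 | cis-2,3-epoxybutane (meso, 2R,3S) | C[C@H]1O[C@H]1C | starting material
11 | bis[2,6-bis(benzyloxy)-4-lithiophenyl]methane | C(c1c(OCc2ccccc2)cc([Li])cc1OCc3ccccc3)c4c(OCc5ccccc5)cc([Li])cc4OCc6ccccc6 | intermediate
12 | bis{2,6-bis(benzyloxy)-4-[(2S,3R)-3-hydroxybutan-2-yl]phenyl}methane | C(c1c(OCc2ccccc2)cc(cc1OCc3ccccc3)[C@H](C)[C@@H](C)O)c4c(OCc5ccccc5)cc(cc4OCc6ccccc6)[C@H](C)[C@@H](C)O | intermediate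
13 | bis{2,6-bis(benzyloxy)-4-[(2S,3R)-3-(methoxymethoxy)butan-2-yl]phenyl}methane | C(c1c(OCc2ccccc2)cc(cc1OCc3ccccc3)[C@H](C)[C@@H](C)OCOC)c4c(OCc5ccccc5)cc(cc4OCc6ccccc6)[C@H](C)[C@@H](C)OCOC | intermediate
14 | 7,7'-methylenebis[(3R,4S)-6,8-bis(benzyloxy)-3,4-dimethylisochromane] | C(c1c(OCc2ccccc2)cc3c(c1OCc4ccccc4)CO[C@H](C)[C@H]3C)c5c(OCc6ccccc6)cc7c(c5OCc8ccccc8)CO[C@H](C)[C@H]7C | intermediate
15 | 7,7'-methylenebis[(3R,4S)-6,8-bis(benzyloxy)-5-bromo-3,4-dimethylisochromane] | C(c1c(OCc2ccccc2)c(Br)c3c(c1OCc4ccccc4)CO[C@H](C)[C@H]3C)c5c(OCc6ccccc6)c(Br)c7c(c5OCc8ccccc8)CO[C@H](C)[C@H]7C | intermediate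
16 | 7,7'-methylenebis[(3R,4S)-6,8-bis(benzyloxy)-5-lithio-3,4-dimethylisochromane] | C(c1c(OCc2ccccc2)c([Li])c3c(c1OCc4ccccc4)CO[C@H](C)[C@H]3C)c5c(OCc6ccccc6)c([Li])c7c(c5OCc8ccccc8)CO[C@H](C)[C@H]7C | intermediate
17 | 7,7'-methylenebis[(3R,4S)-6,8-bis(benzyloxy)-3,4,5-trimethylisochromane] | C(c1c(OCc2ccccc2)c(C)c3c(c1OCc4ccccc4)CO[C@H](C)[C@H]3C)c5c(OCc6ccccc6)c(C)c7c(c5OCc8ccccc8)CO[C@H](C)[C@H]7C | intermediate
18 | 7,7'-methylenebis[(3R,4S)-3,4,5-trimethylisochromane-6,8-diol] | C(c1c(O)c(C)c2c(c1O)CO[C@H](C)[C@H]2C)c3c(O)c(C)c4c(c3O)CO[C@H](C)[C@H]4C | intermediate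
19 | dicitrinone I, (3R,4S)-7-{[(3R,4S)-6,8-dihydroxy-3,4,5-trimethyl-3,4-dihydro-1H-isochromen-7-yl]methyl}-6-hydroxy-3,4,5-trimethyl-3,4-dihydro-8H-isochromen-8-one | CC1=C2C(=CO[C@H](C)[C@H]2C)C(=O)C(Cc2c(O)c(C)c3c(c2O)CO[C@H](C)[C@H]3C)=C1O | target

Total step count: 11. Longest linear sequence: 11 steps (from 1 or 2 to 19).

Steps most likely to fail

Step 6.
- What may go wrong: the ligand may discriminate too weakly between the enantiotopic carbons of so small an epoxide. Part of the aryllithium may be lost by aryl transfer to boron before both ends have reacted. The diastereomers differ only at remote centres and may resist separation.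
- Fallback (from 9, back at 12): the opening is run without chiral ligand (11, 10, BF3·OEt2, −78 °C). It should still be cleanly anti and give 12 together with the enantiomeric diol F1 and the meso diol F2 in statistical proportion.
- Lipase-catalysed acylation (immobilised Candida antarctica lipase B, vinyl acetate, MTBE, 40 °C) follows the Kazlauskas rule and acylates only (R)-carbinols that bear a methyl group. Thus 12 goes on to the diacetate F3, F2 stops at the monoacetate F4, and F1 stays a diol. The stereoisomers thereby become compounds of different polarity that silica gel separates.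
- Methanolysis of F3 (K2CO3, MeOH) returns 12. The same filter can polish ligand-derived material of insufficient purity.

Step 11.
- What may go wrong: hydride abstraction may compete at the bridge methylene or at the C5 methyl groups. The second half may be dehydrogenated at the same rate as the first. The quinone methide may suffer from the acidic hydroquinone formed.
- Fallback without any oxidant (from 12, back at 19): NBS (2 equiv) places one bromine per ring next to the side chain to give the dibromo diol F5. Suzuki–Miyaura methylation (trimethylboroxine, Pd(OAc)2/SPhos, K3PO4, toluene–H2O) gives the dimethyl diol F6. Hydrogenolysis (H2, Pd/C) gives the open hexaol F7, in which C8a is the only free aromatic carbon of each ring.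
- One equivalent of aqueous formaldehyde with catalytic acid, in dilute solution, closes one pyran by a phenolic oxa-Pictet–Spengler reaction to the half-closed pentaol F8. Unchanged F7 is recycled, and doubly closed material is 18.
- Triethyl orthoformate with HCl, the classical closure of the citrinin ring, then formylates C8a of the open half. Acetal formation with the C3 hydroxyl and loss of ethanol give 19, with C1 introduced directly at the formyl level.

Step 9.
- What may go wrong: the aryllithium next to a benzyl ether may pass its charge to the benzylic OCH2 group and trigger a Wittig-type rearrangement. One of the two hindered sites may be protonated instead of methylated.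
- Fallback (from 15, back at 17): the polarity of the bond formation is reversed. The aryl bromide serves as electrophile in a palladium-catalysed Suzuki–Miyaura methylation (trimethylboroxine, Pd(OAc)2/SPhos, K3PO4, toluene–H2O, 100 °C). This involves no carbanion and leads directly to 17.

Further compounds
F1 | step 6 | bis{2,6-bis(benzyloxy)-4-[(2R,3S)-3-hydroxybutan-2-yl]phenyl}methane (enantiomer of 12) | C(c1c(OCc2ccccc2)cc(cc1OCc3ccccc3)[C@@H](C)[C@H](C)O)c4c(OCc5ccccc5)cc(cc4OCc6ccccc6)[C@@H](C)[C@H](C)O
F2 | step 6 | {2,6-bis(benzyloxy)-4-[(2S,3R)-3-hydroxybutan-2-yl]phenyl}{2,6-bis(benzyloxy)-4-[(2R,3S)-3-hydroxybutan-2-yl]phenyl}methane (meso diol) | C(c1c(OCc2ccccc2)cc(cc1OCc3ccccc3)[C@H](C)[C@@H](C)O)c4c(OCc5ccccc5)cc(cc4OCc6ccccc6)[C@@H](C)[C@H](C)O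
F3 | step 6 | bis{4-[(2S,3R)-3-acetoxybutan-2-yl]-2,6-bis(benzyloxy)phenyl}methane (diacetate of 12) | C(c1c(OCc2ccccc2)cc(cc1OCc3ccccc3)[C@H](C)[C@@H](C)OC(C)=O)c4c(OCc5ccccc5)cc(cc4OCc6ccccc6)[C@H](C)[C@@H](C)OC(C)=O
F4 | step 6 | monoacetate of F2, acetylated at the (R)-carbinol | C(c1c(OCc2ccccc2)cc(cc1OCc3ccccc3)[C@H](C)[C@@H](C)OC(C)=O)c4c(OCc5ccccc5)cc(cc4OCc6ccccc6)[C@@H](C)[C@H](C)O
F5 | step 11 | bis{2,6-bis(benzyloxy)-3-bromo-4-[(2S,3R)-3-hydroxybutan-2-yl]phenyl}methane | C(c1c(OCc2ccccc2)cc(c(Br)c1OCc3ccccc3)[C@H](C)[C@@H](C)O)c4c(OCc5ccccc5)cc(c(Br)c4OCc6ccccc6)[C@H](C)[C@@H](C)O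
F6 | step 11 | bis{2,6-bis(benzyloxy)-4-[(2S,3R)-3-hydroxybutan-2-yl]-3-methylphenyl}methane | C(c1c(OCc2ccccc2)cc(c(C)c1OCc3ccccc3)[C@H](C)[C@@H](C)O)c4c(OCc5ccccc5)cc(c(C)c4OCc6ccccc6)[C@H](C)[C@@H](C)O
F7 | step 11 | 2,2'-methylenebis{5-[(2S,3R)-3-hydroxybutan-2-yl]-4-methylbenzene-1,3-diol} | C(c1c(O)cc(c(C)c1O)[C@H](C)[C@@H](C)O)c2c(O)cc(c(C)c2O)[C@H](C)[C@@H](C)O
F8 | step 11 | (3R,4S)-7-{2,6-dihydroxy-4-[(2S,3R)-3-hydroxybutan-2-yl]-3-methylbenzyl}-3,4,5-trimethylisochromane-6,8-diol | C(c1c(O)cc(c(C)c1O)[C@H](C)[C@@H](C)O)c2c(O)c(C)c3c(c2O)CO[C@H](C)[C@H]3C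
F0 | step 9 | none | none
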